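The numbers in the tables are calculated for an exercise, and the scatter is random.

- A catalyst cannot move the point where a reaction ends, yet the autumn flask, with half the J of the midnight flask, stands at 0.0770 M at 21 h against 0.1444 M. So I take J to be lost as it works, and I count its work.

| flask | Z | J | X | time |
|---|---|---|---|---|
| midnight | 0.400 M | 0.0200 M |  |  |
| summer | 0.600 M | 0.0200 M |  |  |
| autumn | 0.400 M | 0.0100 M |  |  |
| dawn | 0.400 M | 0.0200 M | 0.120 M |  |
| noon | 0.400 M | 0.0200 M |  | 130 h |

| run | time / h | [X] / M |
|---|---|---|
| midnight run | 2.6 | 0.0685 |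
| midnight run | 5.2 | 0.1008 |
| midnight run | 7.9 | 0.1211 |
| midnight run | 10 | 0.1284 |
| midnight run | 13 | 0.1354 |
| midnight run | 16 | 0.1415 |
| midnight run | 18 | 0.1422 |
| midnight run | 21 | 0.1444 |
| summer run | 2.6 | 0.0789 |
| summer run | 5.2 | 0.1122 |
| summer run | 7.9 | 0.1316 |
| summer run | 10 | 0.1396 |
| summer run | 13 | 0.1479 |
| summer run | 16 | 0.1505 |
| summer run | 18 | 0.1531 |
| summer run | 21 | 0.1544 |
| autumn run | 2.6 | 0.0350 |
| autumn run | 5.2 | 0.0528 |
| autumn run | 7.9 | 0.0647 |
| autumn run | 10 | 0.0691 |
| autumn run | 13 | 0.0725 |
| autumn run | 16 | 0.0761 |
| autumn run | 18 | 0.0771 |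
| autumn run | 21 | 0.0770 |
| dawn run | 2.6 | 0.1814 |
| dawn run | 5.2 | 0.2112 |
| dawn run | 7.9 | 0.2261 |
| dawn run | 10 | 0.2329 |
| dawn run | 13 | 0.2378 |
| dawn run | 16 | 0.2428 |
| dawn run | 18 | 0.2444 |
| dawn run | 21 | 0.2453 |

(readings scatter by 0.001 M)

1. how the opening rate goes with [Z] round the charge of the midnight run: the exponent of the rate at two percent of Z gone to X (one fixed amount of X, the same in the runs compared)
2. how the opening rate goes with [J] round the charge of the midnight run: the exponent of the rate at two percent of Z gone to X
3. X in the noon run at 130 h, as a share of the Z charged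

- Overall: Z -> X, with J as catalyst.
- Constant volume, constant temperature.
- Readings of a species count what is bound in complexes too.
- An order is taken over about fifteen percent of the charge, up and down.

- My first estimate divides the last reading of X by the J charged. This gives 7.22 in the midnight flask, 7.70 in the autumn flask and 7.72 in the summer flask, even though the summer flask holds 0.600 M of Z against 0.400 M. The last summer reading is 1.07 times the last midnight reading, a smaller factor than the 1.50 between their Z charges.
- The noon flask has the midnight charge, so I multiply the midnight count by its J, which gives 36.1 % of its Z.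
- The weak link is that last reading, since midnight X is still rising. The gain from 13 h to 18 h is 0.476 of the gain over the nearly equal stretch before it.
- If each later stretch keeps gaining that share of the one before, I estimate that the midnight flask ends near 0.148 M.
- Dividing by the J charged gives 7.42, the number I carry: N, the turnover number, meaning X finally made per J charged.
- The Z charged in the midnight flask is more than that final X, so I reckon the end of X from J. For the noon flask I commit to 37.1 %.
- The forecast gives orders of 0.5 in Z and 1 in J, and 37.5 % for the noon flask, a little above my figure. Its ground is that “the catalyst dies after about 7.5 turnovers”.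
- The flask gives orders of 0.47 in Z and 1.0 in J, and 37.3 % for the noon flask.

    J + Z ⇌ JZ, settled at all times (3.180 M⁻¹)
    JZ ⇌ X + J (3.377 h⁻¹, 3.179 M⁻¹ h⁻¹)
    JZ → Yx + Z (0.3960 h⁻¹)
    2 Z → Wa (0.07920 M⁻¹ h⁻¹)

- The noon flask's 37.3 % is 7.45 turnovers per J, against my N of 7.42. The step from JZ to Yx + Z holds it there: with that step taken away, the noon flask reaches 47.3 % instead of 37.3 %. JZ takes the forward step to X + J 8.53 times as fast as it takes this one. The dawn flask, charged with X, adds 0.125 M by 21 h, a count of 6.26, which is less than N.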